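The data are simulated on assumed constants.

Take the logarithm of the free monomer fraction against time and look for its straight stretch.

| setting | gamma | flask |
|---|---|---|
| free monomer | 0.38 M | 0.38 M |
| initiator | 1.3 mM | 1.3 mM |
| remark | the very flask that is asked about, followed so far |  |
| time |  | 20 h |

gamma run (percent of the free monomer charged)

| time / h | monomer in chains / % | free monomer / % |
|---|---|---|
| 0.833 | 9.4 | 90.4 |
| 1.33 | 19.6 | 80.2 |
| 2.00 | 32.8 | 67.2 |
| 3.00 | 49.6 | 50.6 |
| 4.00 | 62.8 | 36.0 |
| 6.00 | 80.4 | 19.4 |
| 10.0 | 95.3 | 5.6 |

(each reading ± 0.5 percentage points)

- whether the average number of monomer units in a chain (chains begun, living or dead) reaches 300 by 20 h (yes / no)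
- average number of monomer units in a chain (chains begun, living or dead) at 20 h

- the average divides the monomer in chains by the number of chains begun, living and dead together
- the analysis behind the earlier runs scatters by 0.5 percentage points, standard deviation
- the earlier runs do not show the number of chains; that part of a forecast is a guess

If free monomer adds to living ends, a straight stretch means a level concentration of those ends, and free monomer then falls by a fixed share each hour (pseudo-first-order). The gamma run has the same charge as the flask. Its slope up to 0.833 h is 0.121 h⁻¹, and its later slopes are steeper, so the reckoning starts at 3.00 h. Two columns give the slope from there to 6.00 h: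

free monomer: 0.320 h⁻¹

remainder left by monomer in chains: 0.315 h⁻¹

They agree. Call the first the fade rate, the logarithmic loss of free monomer per hour.

From 6.00 h to 10.0 h the columns part, at 0.311 h⁻¹ and 0.357 h⁻¹, the second higher than the first. The gamma readings at 10.0 h add up to 101%, over the charge, so at least one of them stands high. The second slope is taken to be the one that cheats, because the first stays beside the fade rate.

Carried forward from the gamma reading at 6.00 h, the fade rate leaves this fraction of free monomer in the flask at 20 h:

0.221%

So on this reckoning nearly all the free monomer charged has reacted by then. The average then depends on the number of chains begun, which the readings do not show, so this reckoning commits to no length.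

The forecast says no and gives 290 units, on the ground that “all the initiator has probably started chains”.

The flask answers yes: it holds 436 units per chain at 20 h, and the average reaches 300 at 4.35 h.

    free monomer + initiator → living end + monomer in chains (k = 5.92 × 10⁻⁴ L mol⁻¹ s⁻¹)
    free monomer + living end → monomer in chains + living end, rate k2*[living end]*[free monomer] (k = 0.103 L mol⁻¹ s⁻¹)
    free monomer + initiator → spent initiator (k = 2.86 × 10⁻⁴ L mol⁻¹ s⁻¹)

The fade rate divided by the addition constant 0.103 L mol⁻¹ s⁻¹ gives 0.863 mM of living end, 66.3% of the initiator charge. Counting one chain per living end, the reacted free monomer over that count is 440 units per chain. The flask itself holds 8.68 × 10⁻⁴ M of living end at 20.0 h.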